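**Strategy.** The macrocycle is disconnected at the diaryl ether joining O-5 of catechol ring A to C-1 of para-phenylene ring B. In the target the ring-B carbon ortho to that oxygen (C-2) carries only hydrogen, so it can hold a nitro group temporarily. In one operation the ring-A phenoxide of a linear A–D–C–B chain displaces fluoride ortho to that nitro group, forging the last skeletal C–O bond and the 19-membered ring. The precursor is the tetramethyl ether with a single free ring-A hydroxyl, a copper-made C–O–D ether, two ethano bridges from Wittig/reduction sequences, and a 4-fluoro-3-nitrophenyl terminus. Denitration via the aniline and demethylation finish the synthesis.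

Key step: step 11

Remark on the chemistry: the target has no stereocentre and the 19-membered ring is assumed to be conformationally mobile, so no element of chirality has to be set. Each ring is numbered from its bridge-bearing carbon as C-1 (A and C: oxygens at 3, 4, 5; D: meta-phenylene; B: para-phenylene). Alkenes 6 and 15 are carried as E/Z mixtures because both isomers converge on reduction.

**Step 1**
Reactants: 1 3-hydroxy-4,5-dimethoxybenzaldehyde
Product: 2 3,4-dimethoxy-5-(methoxymethoxy)benzaldehyde
Conditions: MOMCl, iPr2NEt, CH2Cl2, 0 °C to rt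
Reagents that add atoms: chloromethyl methyl ether, COCCl
Why: O-alkylation of the phenol with the reactive α-chloro ether (MOM protection) masks the future SNAr nucleophile as an acetal that is inert to base, hydride, Pd/H2 and copper catalysis and is later removed by mild acid without touching methyl ethers.

**Step 2**
Reactants: 3 [3-(benzyloxy)phenyl]methanol
Product: 4 [3-(benzyloxy)benzyl]triphenylphosphonium bromide
Conditions: PPh3·HBr, MeCN, reflux
Reagents that add atoms: triphenylphosphine hydrobromide, [Br-].c1ccc(cc1)[PH+](c1ccccc1)c1ccccc1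
Why: Acid-assisted substitution of the benzylic hydroxyl by triphenylphosphine gives the Wittig salt directly, and the aryl benzyl ether is stable to this weakly acidic salt.

**Step 3**
Reactants: 2 3,4-dimethoxy-5-(methoxymethoxy)benzaldehyde; 4 [3-(benzyloxy)benzyl]triphenylphosphonium bromide
Product: 6 1-{2-[3-(benzyloxy)phenyl]ethenyl}-3,4-dimethoxy-5-(methoxymethoxy)benzene (E/Z mixture), via benzylidene phosphorane 5 (not isolated)
Conditions: KOtBu, THF, 0 °C; then 2, 0 °C to rt
Reagents that add atoms: none
Why: Wittig olefination of a semi-stabilised benzylic ylide with an aromatic aldehyde reliably forms the A–D stilbene, whose geometry is irrelevant because the double bond is saturated next.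

**Step 4**
Reactants: 6 1-{2-[3-(benzyloxy)phenyl]ethenyl}-3,4-dimethoxy-5-(methoxymethoxy)benzene
Product: 7 3-{2-[3,4-dimethoxy-5-(methoxymethoxy)phenyl]ethyl}phenol
Conditions: H2 (1 atm), 10% Pd/C, EtOAc–EtOH, rt
Reagents that add atoms: none
Why: Heterogeneous catalytic hydrogenation saturates the stilbene and hydrogenolyses the benzyl ether in the same operation, leaving the MOM acetal and methyl ethers intact, so that only the ring-D phenol is free.

**Step 5**
Reactants: 7 3-{2-[3,4-dimethoxy-5-(methoxymethoxy)phenyl]ethyl}phenol; 8 3-bromo-4,5-dimethoxybenzaldehyde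
Product: 9 3-(3-{2-[3,4-dimethoxy-5-(methoxymethoxy)phenyl]ethyl}phenoxy)-4,5-dimethoxybenzaldehyde
Conditions: CuI (cat.), N,N-dimethylglycine·HCl (cat.), Cs2CO3, dioxane, 95 °C
Reagents that add atoms: none
Why: Ligand-accelerated Ullmann C–O coupling joins the only free phenol (ring D) to the aryl bromide of ring C, and these mild copper conditions tolerate the non-enolisable aldehyde and the acetal.

**Step 6**
Reactants: 9 3-(3-{2-[3,4-dimethoxy-5-(methoxymethoxy)phenyl]ethyl}phenoxy)-4,5-dimethoxybenzaldehyde
Product: 10 [3-(3-{2-[3,4-dimethoxy-5-(methoxymethoxy)phenyl]ethyl}phenoxy)-4,5-dimethoxyphenyl]methanol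
Conditions: NaBH4, MeOH–THF, 0 °C
Reagents that add atoms: none
Why: Borohydride reduction of the aryl aldehyde to the benzylic alcohol is chemoselective, since nothing else in the molecule is reducible by hydride.

**Step 7**
Reactants: 10 [3-(3-{2-[3,4-dimethoxy-5-(methoxymethoxy)phenyl]ethyl}phenoxy)-4,5-dimethoxyphenyl]methanol
Product: 12 [3-(3-{2-[3,4-dimethoxy-5-(methoxymethoxy)phenyl]ethyl}phenoxy)-4,5-dimethoxybenzyl]triphenylphosphonium bromide, via benzylic bromide 11 (not isolated)
Conditions: CBr4, PPh3, CH2Cl2, 0 °C; then PPh3, toluene, 80 °C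
Reagents that add atoms: carbon tetrabromide, BrC(Br)(Br)Br; triphenylphosphine, c1ccc(cc1)P(c1ccccc1)c1ccccc1
Why: The Appel reaction brominates the alcohol under neutral conditions that spare the acid-labile MOM group, and the labile electron-rich benzyl bromide is quaternised in the same flask by SN2 attack of triphenylphosphine.

**Step 8**
Reactants: 12 [3-(3-{2-[3,4-dimethoxy-5-(methoxymethoxy)phenyl]ethyl}phenoxy)-4,5-dimethoxybenzyl]triphenylphosphonium bromide; 13 4-fluoro-3-nitrobenzaldehyde
Product: 15 MOM-protected seco stilbene, i.e. 10 with its CH2OH replaced by CH=CH–(4-fluoro-3-nitrophenyl) (E/Z mixture), via benzylidene phosphorane 14 (not isolated)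
Conditions: K2CO3, 18-crown-6 (cat.), CH2Cl2, reflux
Reagents that add atoms: none
Why: A Wittig reaction under solid–liquid phase-transfer conditions uses carbonate, which is basic enough to form the benzylic ylide but not nucleophilic enough to displace the activated fluoride, and the very electrophilic aldehyde traps the ylide as it forms while the ring-A oxygen stays masked.

**Step 9**
Reactants: 15 MOM-protected seco stilbene
Product: 16 MOM-protected seco bibenzyl, i.e. 2-fluoro-5-{2-[3-(3-{2-[3,4-dimethoxy-5-(methoxymethoxy)phenyl]ethyl}phenoxy)-4,5-dimethoxyphenyl]ethyl}nitrobenzene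
Conditions: TsNHNH2 (excess, portionwise), NaOAc, DME–H2O, reflux
Reagents that add atoms: none
Why: Diimide generated in situ transfers H2 to the C=C bond through a concerted cyclic transition state and does not reduce the nitro group or the aryl fluoride, which catalytic hydrogenation would not spare.

**Step 10**
Reactants: 16 MOM-protected seco bibenzyl
Product: 17 seco phenol, 5-{2-[3-(5-{2-(4-fluoro-3-nitrophenyl)ethyl}-2,3-dimethoxyphenoxy)phenyl]ethyl}-2,3-dimethoxyphenol
Conditions: 3 M aq. HCl, MeOH–THF, 50 °C
Reagents that add atoms: none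
Why: Acid-catalysed acetal methanolysis removes the MOM group, while methyl ethers, the diaryl ether and the fluoronitroarene (electrophilic only towards bases and nucleophiles) are inert to acid.

**Step 11**
Reactants: 17 seco phenol
Product: 18 nitro macrocycle tetramethyl ether (19-membered A–O–B–CH2CH2–C–O–D–CH2CH2 ring with NO2 on ring B ortho to the new ether oxygen)
Conditions: K2CO3 (excess), degassed dry DMF, Ar, 60 °C; 17 added by syringe pump to a final concentration of about 2–3 mM
Reagents that add atoms: none
Why: Carbonate deprotonates the only free phenol, the ring-A hydroxyl meta to the bridge, and the phenoxide adds to the fluorine-bearing C-4 of ring B to give a Meisenheimer σ-complex stabilised by the ortho nitro group, from which fluoride is expelled to fix the A–O–B ether (addition–elimination SNAr). The closest known reaction type is the intramolecular SNAr macroetherification of phenols onto 4-fluoro-3-nitrophenyl units used for cyclic diaryl ether natural products. The single ring formed is the 19-membered macrocycle, closed end-to-end by C–O bond formation between the two termini of the A–D–C–B chain, with the attacked ring-B carbon becoming a ring member. No stereocentre is created. The step needs site selectivity and selectivity for ring closure over chain growth: the first follows from 17 having one phenol and one electron-poor C–F carbon (all other oxygens are methyl or aryl ethers), the second from a low stationary phenoxide concentration maintained by slow addition into dilute carbonate/DMF. The ring-A oxygen, flanked by a methoxy group on an electron-rich ring, is a poor partner for copper coupling but a good SNAr donor, which is why this bond is formed last.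

**Step 12**
Reactants: 18 nitro macrocycle tetramethyl ether
Product: 19 amino macrocycle tetramethyl ether
Conditions: H2 (1 atm), 10% Pd/C, EtOAc–MeOH, rt
Reagents that add atoms: none
Why: Catalytic hydrogenation reduces the aryl nitro group to the aniline, and the only other functions present (aryl methyl ethers, diaryl ethers, saturated bridges) are inert.

**Step 13**
Reactants: 19 amino macrocycle tetramethyl ether
Product: 21 macrocycle tetramethyl ether, via arenediazonium chloride 20 (not isolated)
Conditions: NaNO2, 2 M aq. HCl, THF, 0 °C; then 50% aq. H3PO2, Cu2O (cat.), 0 °C to rt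
Reagents that add atoms: none
Why: Diazotisation followed by hypophosphorous acid hydrodediazoniation replaces N2+ by H through an aryl radical chain in which fast hydrogen-atom transfer from H3PO2 outruns radical attack on the neighbouring ring.

**Step 14**
Reactants: 21 macrocycle tetramethyl ether
Product: 22 target tetraphenol CNP0511668.0
Conditions: BBr3 (excess), CH2Cl2, −78 °C to rt; MeOH/H2O quench; work-up under Ar with aq. Na2S2O4
Reagents that add atoms: none
Why: Boron tribromide demethylation (Lewis acid complexation, then bromide SN2 at methyl) cleaves all four aryl methyl ethers but not the diaryl ether bonds, whose sp2 carbons cannot undergo that displacement.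

**Compound list**
1 | 3-hydroxy-4,5-dimethoxybenzaldehyde | COc1cc(C=O)cc(O)c1OC | starting material
2 | 3,4-dimethoxy-5-(methoxymethoxy)benzaldehyde | COCOc1cc(C=O)cc(OC)c1OC | intermediate
3 | [3-(benzyloxy)phenyl]methanol | OCc1cccc(OCc2ccccc2)c1 | starting material
4 | [3-(benzyloxy)benzyl]triphenylphosphonium bromide | [Br-].c1ccc(COc2cccc(C[P+](c3ccccc3)(c3ccccc3)c3ccccc3)c2)cc1 | intermediate
5 | [3-(benzyloxy)benzylidene]triphenylphosphorane | c1ccc(COc2cccc(C=P(c3ccccc3)(c3ccccc3)c3ccccc3)c2)cc1 | intermediate (not isolated)
6 | 1-{2-[3-(benzyloxy)phenyl]ethenyl}-3,4-dimethoxy-5-(methoxymethoxy)benzene, E/Z mixture (geometry undefined) | COCOc1cc(C=Cc2cccc(OCc3ccccc3)c2)cc(OC)c1OC | intermediate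
7 | 3-{2-[3,4-dimethoxy-5-(methoxymethoxy)phenyl]ethyl}phenol | COCOc1cc(CCc2cccc(O)c2)cc(OC)c1OC | intermediate
8 | 3-bromo-4,5-dimethoxybenzaldehyde | COc1cc(C=O)cc(Br)c1OC | starting material
9 | 3-(3-{2-[3,4-dimethoxy-5-(methoxymethoxy)phenyl]ethyl}phenoxy)-4,5-dimethoxybenzaldehyde | COCOc1cc(CCc2cccc(Oc3cc(C=O)cc(OC)c3OC)c2)cc(OC)c1OC | intermediate
10 | [3-(3-{2-[3,4-dimethoxy-5-(methoxymethoxy)phenyl]ethyl}phenoxy)-4,5-dimethoxyphenyl]methanol | COCOc1cc(CCc2cccc(Oc3cc(CO)cc(OC)c3OC)c2)cc(OC)c1OC | intermediate
11 | benzylic bromide of 10 (CH2Br in place of CH2OH) | COCOc1cc(CCc2cccc(Oc3cc(CBr)cc(OC)c3OC)c2)cc(OC)c1OC | intermediate (not isolated)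
12 | [3-(3-{2-[3,4-dimethoxy-5-(methoxymethoxy)phenyl]ethyl}phenoxy)-4,5-dimethoxybenzyl]triphenylphosphonium bromide | [Br-].COCOc1cc(CCc2cccc(Oc3cc(C[P+](c4ccccc4)(c4ccccc4)c4ccccc4)cc(OC)c3OC)c2)cc(OC)c1OC | intermediate
13 | 4-fluoro-3-nitrobenzaldehyde | O=Cc1ccc(F)c(c1)[N+](=O)[O-] | starting material
14 | benzylidene phosphorane derived from 12 | COCOc1cc(CCc2cccc(Oc3cc(C=P(c4ccccc4)(c4ccccc4)c4ccccc4)cc(OC)c3OC)c2)cc(OC)c1OC | intermediate (not isolated)
15 | MOM-protected seco stilbene, E/Z mixture (geometry undefined) | COCOc1cc(CCc2cccc(Oc3cc(C=Cc4ccc(F)c(c4)[N+](=O)[O-])cc(OC)c3OC)c2)cc(OC)c1OC | intermediate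
16 | MOM-protected seco bibenzyl | COCOc1cc(CCc2cccc(Oc3cc(CCc4ccc(F)c(c4)[N+](=O)[O-])cc(OC)c3OC)c2)cc(OC)c1OC | intermediate
17 | seco phenol fluoronitroarene (key-step precursor) | COc1cc(CCc2cccc(c2)Oc2cc(CCc3ccc(F)c(c3)[N+](=O)[O-])cc(OC)c2OC)cc(O)c1OC | intermediate
18 | nitro macrocycle tetramethyl ether (key-step product) | COc1cc2cc(c1OC)Oc1ccc(cc1[N+](=O)[O-])CCc1cc(OC)c(OC)c(c1)Oc1cccc(c1)CC2 | intermediate
19 | amino macrocycle tetramethyl ether | COc1cc2cc(c1OC)Oc1ccc(cc1N)CCc1cc(OC)c(OC)c(c1)Oc1cccc(c1)CC2 | intermediate
20 | macrocyclic arenediazonium chloride | COc1cc2cc(c1OC)Oc1ccc(cc1[N+]#N)CCc1cc(OC)c(OC)c(c1)Oc1cccc(c1)CC2.[Cl-] | intermediate (not isolated)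
21 | macrocycle tetramethyl ether | COc1cc2cc(c1OC)Oc1ccc(cc1)CCc1cc(OC)c(OC)c(c1)Oc1cccc(c1)CC2 | intermediate
22 | CNP0511668.0 (macrocyclic bis-bibenzyl tetraphenol, achiral) | Oc1cc2cc(c1O)Oc1ccc(cc1)CCc1cc(O)c(O)c(c1)Oc1cccc(c1)CC2 | target

**Step count.** Total: 14 steps. Longest linear sequence: 13 steps (from 1 through steps 1 and 3–14; step 2 is a one-step side branch).

**Steps most likely to fail**

Step 11 (macrocyclisation). Chain growth by intermolecular ether formation may outrun ring closure, and a slow closure would give time for fluoride capture by dimethylamine from DMF or for oxidation of the electron-rich phenoxide. The fallback forms the A–O–B ether intermolecularly and closes the ring at the B–C bridge instead. It sets out from 10 and returns at 19.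
- Acidic methanolysis of 10 should give the phenol benzyl alcohol F1.
- Its phenoxide (K2CO3, DMF, rt) should displace fluoride from the doubly activated aldehyde 13 to give the nitro diaryl ether aldehyde F2.
- PPh3·HBr in refluxing MeCN should convert the benzylic alcohol into the formyl phosphonium bromide F3.
- Slow addition of F3 to base at high dilution should close the ring by intramolecular Wittig reaction to the macrocyclic nitrostilbene F4.
- Hydrogenation over Pd/C should reduce both the alkene and the nitro group, giving 19.

Step 5 (Ullmann coupling). Oxidative addition at the ortho-methoxylated, electron-rich bromide may be sluggish, so that hydrodebromination and base-induced degradation of the aldehyde compete. The fallback inverts the polarity of the coupling. It sets out from 2 and returns at 9.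
- Wittig reaction of 2 with commercial (3-bromobenzyl)triphenylphosphonium bromide (KOtBu, THF) should give the bromostilbene F5.
- Diimide reduction (TsNHNH2, NaOAc), which keeps the aryl bromide, should give the bromobibenzyl F6.
- Copper-catalysed (CuI, N,N-dimethylglycine, Cs2CO3) or palladium-catalysed C–O coupling of this unhindered bromide with the guaiacol-type phenol 1 should give 9.

Step 9 (diimide reduction). Hydrogen transfer to the conjugated stilbene may stall before completion, and at reflux the activated fluoride may be displaced by sulfinate or acetate. The fallback builds the saturated bridge directly, with no alkene to reduce next to the fluoronitroarene. It sets out from 9 and returns at 16.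
- Methylenation of 9 (MePPh3Br, KOtBu, THF) should give the styrene F7.
- Anti-Markovnikov hydroboration with 9-BBN should give the B-alkyl borane F8.
- B-alkyl Suzuki–Miyaura coupling of F8 with commercial 4-bromo-1-fluoro-2-nitrobenzene (Pd(dppf)Cl2, K3PO4, THF–DMF, 50 °C) should give 16.

**Further compounds**
F1 | step 11 | 5-[2-(3-{[5-(hydroxymethyl)-2,3-dimethoxyphenyl]oxy}phenyl)ethyl]-2,3-dimethoxyphenol | COc1cc(CCc2cccc(Oc3cc(CO)cc(OC)c3OC)c2)cc(O)c1OC
F2 | step 11 | 4-{5-[2-(3-{[5-(hydroxymethyl)-2,3-dimethoxyphenyl]oxy}phenyl)ethyl]-2,3-dimethoxyphenoxy}-3-nitrobenzaldehyde | COc1cc(CCc2cccc(Oc3cc(CO)cc(OC)c3OC)c2)cc(Oc2ccc(C=O)cc2[N+](=O)[O-])c1OC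
F3 | step 11 | benzyltriphenylphosphonium bromide derived from F2 (CH2PPh3+ Br− in place of CH2OH) | [Br-].COc1cc(CCc2cccc(Oc3cc(C[P+](c4ccccc4)(c4ccccc4)c4ccccc4)cc(OC)c3OC)c2)cc(Oc2ccc(C=O)cc2[N+](=O)[O-])c1OC
F4 | step 11 | macrocyclic nitrostilbene tetramethyl ether (E/Z mixture, geometry undefined) | COc1cc2cc(c1OC)Oc1ccc(cc1[N+](=O)[O-])C=Cc1cc(OC)c(OC)c(c1)Oc1cccc(c1)CC2
F5 | step 5 | 1-bromo-3-{2-[3,4-dimethoxy-5-(methoxymethoxy)phenyl]ethenyl}benzene (E/Z mixture, geometry undefined) | COCOc1cc(C=Cc2cccc(Br)c2)cc(OC)c1OC
F6 | step 5 | 1-bromo-3-{2-[3,4-dimethoxy-5-(methoxymethoxy)phenyl]ethyl}benzene | COCOc1cc(CCc2cccc(Br)c2)cc(OC)c1OC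
F7 | step 9 | styrene derived from 9 (CH=CH2 in place of CHO) | COCOc1cc(CCc2cccc(Oc3cc(C=C)cc(OC)c3OC)c2)cc(OC)c1OC
F8 | step 9 | B-alkyl-9-borabicyclo[3.3.1]nonane from hydroboration of F7 | COCOc1cc(CCc2cccc(Oc3cc(CCB4C5CCCC4CCC5)cc(OC)c3OC)c2)cc(OC)c1OC
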